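The ratio of two top readings of E carries this flask: the midnight run tops at 10.2% and the dawn run at 13.2%, a ratio of 1.29 for a starting [X] larger by a factor of 1.50 at equal equivalents of G.

| flask | X | G | remark | time |
|---|---|---|---|---|
| midnight | 0.010 M | 2.5 equiv | run made earlier |  |
| dawn | 0.015 M | 2.5 equiv | run made earlier |  |
| flask | 0.020 M | 2.50 equiv |  | 2.0 h |

- midnight (time / min: E / %, X / %): 5.00: 2.1, 69.7; 8.00: 4.6, 59.3; 15.0: 6.7, 39.5; 25.0: 9.9, 23.9; 40.0: 10.1, 13.4; 80.0: 10.2, 4.1
- dawn (time / min: E / %, X / %): 5.00: 4.0, 60.4; 8.00: 6.4, 45.0; 15.0: 12.0, 27.6; 25.0: 13.2, 15.1; 40.0: 12.1, 6.6; 80.0: 10.6, 1.5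

(scatter of a reading: 0.5 percentage points)

- steps under discussion: E <-> Q; X + G -> J; G + J -> E

* the moment within 2.0 h at which there is most E
* the amount of E, in percent of the X charged, at that time
* the first time at which E reaches 4.6%, in the same percent

The ladder begins with the capture of X by G, with G in excess roughly a pseudo-first-order decay. Its life, read from the first dawn point and scaled by the charge, comes to 7.44 min in the flask, shorter than the 25.0 min of the dawn peak in E. The next rung is the top of E, where making from G and J balances net drain into Q. Making is a meeting of two species and drain a first-order step, so at equal shares of J, G and E their ratio climbs with starting [X], while the falling shares of J and G and the rising share of E carry it down through one as a run goes on. The exponent that turns the charge ratio into the top ratio, the top gain 0.636, stands below one and is rough, each top carrying a scatter of 0.5 percentage points. The last rung is the slow approach to a floor, where E reads 10.2% and 10.6% at 80.0 min in the two runs.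

My own reckoning carries the dawn top up by the gain to 15.8% in the flask. The forecast, holding that “E then behaves roughly as a steady-state level”, gives less: 15.3% at 0.36 h, with the asked level reached at 0.083 h.

The flask gives 15.4% at 0.336 h and reaches the asked level at 0.0668 h, earlier than the low end of the forecast's range, 0.07 h.

    E ⇌ Q (K = 7.80, k = 0.140 /min)
    X + G → J (k = 3.00 /M/min)
    G + J → E (k = 1.50 /M/min)

The top gain, applied to the flask's top, reckons 37.1% for the neighbouring flask with 0.080 M of X, and that flask gives 33.5%.

The runs are calculated with made-up constants; noise was put on by code.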